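Both pyranones are disconnected at their carbonyl–arene bonds, C4–C4a and C4''–C4a''. The feature exploited is that C4a (ring A) sits ortho to O1 and para to the C7 methoxy group, while C4a'' (ring D) sits ortho to O1'' and para to the C7'' oxygen, so each carbon is the natural site for an intramolecular acylation. One treatment of a diacid with P2O5 in MeSO3H should therefore close rings C and F together. The precursor is a ring B–ring D biaryl carrying two (Z)-3-aryloxyacrylic acid arms. Its ring D oxygens are differentiated from the outset (one isopropyl ether, one vinyl ether), which removes any statistical O-functionalisation of a free resorcinol.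

Key step: step 10

Remark: the target has no stereocentre and its ring B–ring D axis is drawn without configuration, so no axial control is attempted; compounds 1, 6 and 12 are taken as catalogue chemicals; the Z vinyl ethers are drawn as the isomers expected from anti addition.

Step 1
Reactants: 1 2-bromo-4-iodo-1-methoxybenzene; 2 ethyl propiolate
Product: 3 ethyl 3-(3-bromo-4-methoxyphenyl)prop-2-ynoate
Conditions: PdCl2(PPh3)2 (cat.), CuI (cat.), K2CO3, THF, 60 °C, excess 2
Reagents that add atoms: none
Why: Sonogashira coupling with an inorganic base (no amine that could add to the propiolate), in which zerovalent palladium should insert into the C–I bond far faster than into the C–Br bond ortho to the methoxy group.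

Step 2
Reactants: 3 ethyl 3-(3-bromo-4-methoxyphenyl)prop-2-ynoate; 4 3-methoxyphenol
Product: 5 ethyl (Z)-3-(3-bromo-4-methoxyphenyl)-3-(3-methoxyphenoxy)prop-2-enoate
Conditions: K2CO3 (0.5 equiv), DMF, 80 °C
Reagents that add atoms: none
Why: Base-mediated oxa-Michael addition of the phenoxide to the aryl alkynoate at the aryl-bearing carbon, with anti addition expected to favour the Z vinyl ether; any E isomer can be carried on because the geometry equilibrates in the acid of step 10.

Step 3
Reactants: 6 3-isopropoxyphenol
Product: 7 1-isopropoxy-3-(methoxymethoxy)benzene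
Conditions: MOMCl, i-Pr2NEt, CH2Cl2, 0 °C to rt
Reagents that add atoms: chloromethyl methyl ether (MOMCl), COCCl
Why: Routine O-alkylation of a phenol to its methoxymethyl ether, which serves both as protecting group and as directing group for step 4.

Step 4
Reactants: 7 1-isopropoxy-3-(methoxymethoxy)benzene
Product: 9 2-[2-isopropoxy-6-(methoxymethoxy)phenyl]-4,4,5,5-tetramethyl-1,3,2-dioxaborolane, via aryllithium 8 (not isolated)
Conditions: n-BuLi, THF, 0 °C to rt; then i-PrOBpin, −78 °C to rt; aq NH4Cl
Reagents that add atoms: 2-isopropoxy-4,4,5,5-tetramethyl-1,3,2-dioxaborolane (i-PrOBpin), CC(C)OB1OC(C)(C)C(C)(C)O1; n-butyllithium, [Li]CCCC (its lithium stands in intermediate 8 only)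
Why: Directed ortho-metalation at the carbon flanked by the methoxymethoxy and isopropoxy groups (cooperative direction by both oxygens), followed by borylation of the aryllithium with the boronic ester.

Step 5
Reactants: 5 ethyl (Z)-3-(3-bromo-4-methoxyphenyl)-3-(3-methoxyphenoxy)prop-2-enoate; 9 2-[2-isopropoxy-6-(methoxymethoxy)phenyl]-4,4,5,5-tetramethyl-1,3,2-dioxaborolane
Product: 10 ethyl (Z)-3-[2'-isopropoxy-6-methoxy-6'-(methoxymethoxy)biphenyl-3-yl]-3-(3-methoxyphenoxy)prop-2-enoate
Conditions: Pd(OAc)2 (cat.), SPhos (2-dicyclohexylphosphino-2',6'-dimethoxybiphenyl), K3PO4, toluene/H2O, 90 °C, excess 9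
Reagents that add atoms: none
Why: Suzuki–Miyaura coupling with a bulky electron-rich biarylphosphine suited to tri-ortho-substituted biaryls; the trisubstituted enoate and its ester should tolerate the mild phosphate base.

Step 6
Reactants: 10 ethyl (Z)-3-[2'-isopropoxy-6-methoxy-6'-(methoxymethoxy)biphenyl-3-yl]-3-(3-methoxyphenoxy)prop-2-enoate
Product: 11 ethyl (Z)-3-(2'-hydroxy-6'-isopropoxy-6-methoxybiphenyl-3-yl)-3-(3-methoxyphenoxy)prop-2-enoate
Conditions: HCl (cat.), EtOH/THF, rt to 40 °C
Reagents that add atoms: none
Why: Acid-catalysed acetal cleavage of the methoxymethyl ether, where protonation at the acetal oxygen is much easier than C-protonation of the ester-conjugated vinyl ether; ethanol keeps any ester exchange degenerate and the aryl isopropyl ether is stable to dilute acid.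

Step 7
Reactants: 12 1-iodo-4-isopropoxybenzene; 2 ethyl propiolate
Product: 13 ethyl 3-(4-isopropoxyphenyl)prop-2-ynoate
Conditions: PdCl2(PPh3)2 (cat.), CuI (cat.), K2CO3, THF, 60 °C, excess 2
Reagents that add atoms: none
Why: The same amine-free Sonogashira coupling as in step 1, here on a simple aryl iodide.

Step 8
Reactants: 11 ethyl (Z)-3-(2'-hydroxy-6'-isopropoxy-6-methoxybiphenyl-3-yl)-3-(3-methoxyphenoxy)prop-2-enoate; 13 ethyl 3-(4-isopropoxyphenyl)prop-2-ynoate
Product: 14 diethyl diester, ethyl (Z)-3-[2'-{[(Z)-3-ethoxy-1-(4-isopropoxyphenyl)-3-oxoprop-1-en-1-yl]oxy}-6'-isopropoxy-6-methoxybiphenyl-3-yl]-3-(3-methoxyphenoxy)prop-2-enoate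
Conditions: Cs2CO3 (0.5 equiv), DMF, 80 °C, slight excess of 13
Reagents that add atoms: none
Why: Oxa-Michael addition of the single free ring D phenoxide to the alkynoate, which is far more electrophilic than the beta,beta-disubstituted vinyl ether already present, so aryloxy exchange there should not compete.

Step 9
Reactants: 14 diethyl diester
Product: 15 diacid, (Z)-3-[2'-{[(Z)-2-carboxy-1-(4-isopropoxyphenyl)ethenyl]oxy}-6'-isopropoxy-6-methoxybiphenyl-3-yl]-3-(3-methoxyphenoxy)prop-2-enoic acid
Conditions: LiOH·H2O, THF/EtOH/H2O, 40 °C; then 1 M HCl to pH 3, 0 °C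
Reagents that add atoms: lithium hydroxide, [Li+].[OH-] (its oxygen ends in each carboxyl group)
Why: Saponification of both ethyl esters by acyl–oxygen cleavage; the donor-substituted, fully substituted beta carbon of each vinyl ether resists conjugate attack by hydroxide.

Step 10
Reactants: 15 diacid
Product: 16 7-methoxy-2-{4-methoxy-3-[7-isopropoxy-2-(4-isopropoxyphenyl)-4-oxo-4H-chromen-8-yl]phenyl}-4H-chromen-4-one
Conditions: P2O5/MeSO3H (1:10 w/w), rt to 45 °C; ice water
Reagents that add atoms: none
Why: In P2O5/MeSO3H each carboxylic acid is dehydrated to a mixed anhydride or acylium ion, which attacks the ortho carbon of its own aryloxy ring and rearomatises by proton loss (intramolecular Friedel–Crafts acylation). The closest known reaction is the Ruhemann flavone synthesis, the acid-promoted cyclisation of 3-aryloxycinnamic acids. Ring C closes by attack of C4a (ring A) on the acyl carbon C4 and ring F by attack of C4a'' (ring D) on C4'', each a six-membered closure that is exo to the C=O bond. No stereocentre is created. The step needs regioselectivity on ring A, where the carbon para to the methoxy group is both more activated and less crowded than the carbon between the two oxygens, whereas ring D offers only one free ortho carbon (para to its isopropoxy group); five-membered closure onto ring B or ring E would have to occur meta to their alkoxy groups and should not compete. Any E vinyl ether should equilibrate to the cyclisable Z form through reversible protonation at the alpha carbon.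

Step 11
Reactants: 16 7-methoxy-2-{4-methoxy-3-[7-isopropoxy-2-(4-isopropoxyphenyl)-4-oxo-4H-chromen-8-yl]phenyl}-4H-chromen-4-one
Product: 17 7-hydroxy-2-(4-hydroxyphenyl)-8-[2-methoxy-5-(7-methoxy-4-oxo-4H-chromen-2-yl)phenyl]-4H-chromen-4-one (target)
Conditions: BCl3 (excess, 1 M in CH2Cl2), CH2Cl2, −78 to 0 °C; MeOH, then H2O
Reagents that add atoms: none
Why: Lewis-acid dealkylation in which BCl3 cleaves secondary (isopropyl) aryl ethers much faster than aryl methyl ethers that lack a neighbouring carbonyl for chelation, and neither the C7 nor the C4' methoxy group has one.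

Compound list
1 | 2-bromo-4-iodo-1-methoxybenzene | COc1ccc(I)cc1Br | starting material
2 | ethyl propiolate | C#CC(=O)OCC | starting material
3 | ethyl 3-(3-bromo-4-methoxyphenyl)prop-2-ynoate | CCOC(=O)C#Cc1ccc(OC)c(Br)c1 | intermediate
4 | 3-methoxyphenol | COc1cccc(O)c1 | starting material
5 | ethyl (Z)-3-(3-bromo-4-methoxyphenyl)-3-(3-methoxyphenoxy)prop-2-enoate | COc1cccc(O/C(=C\C(=O)OCC)c2ccc(OC)c(Br)c2)c1 | intermediate
6 | 3-isopropoxyphenol | CC(C)Oc1cccc(O)c1 | starting material
7 | 1-isopropoxy-3-(methoxymethoxy)benzene | COCOc1cccc(OC(C)C)c1 | intermediate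
8 | [2-isopropoxy-6-(methoxymethoxy)phenyl]lithium | [Li]c1c(OCOC)cccc1OC(C)C | intermediate (not isolated)
9 | 2-[2-isopropoxy-6-(methoxymethoxy)phenyl]-4,4,5,5-tetramethyl-1,3,2-dioxaborolane | COCOc1cccc(OC(C)C)c1B1OC(C)(C)C(C)(C)O1 | intermediate
10 | ethyl (Z)-3-[2'-isopropoxy-6-methoxy-6'-(methoxymethoxy)biphenyl-3-yl]-3-(3-methoxyphenoxy)prop-2-enoate | COc1cccc(O/C(=C\C(=O)OCC)c2ccc(OC)c(-c3c(OCOC)cccc3OC(C)C)c2)c1 | intermediate
11 | ethyl (Z)-3-(2'-hydroxy-6'-isopropoxy-6-methoxybiphenyl-3-yl)-3-(3-methoxyphenoxy)prop-2-enoate | COc1cccc(O/C(=C\C(=O)OCC)c2ccc(OC)c(-c3c(O)cccc3OC(C)C)c2)c1 | intermediate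
12 | 1-iodo-4-isopropoxybenzene | CC(C)Oc1ccc(I)cc1 | starting material
13 | ethyl 3-(4-isopropoxyphenyl)prop-2-ynoate | CCOC(=O)C#Cc1ccc(OC(C)C)cc1 | intermediate
14 | diethyl diester: ring B–ring D biaryl with an ethyl (Z)-3-(3-methoxyphenoxy)acrylate arm on ring B and an ethyl (Z)-3-(4-isopropoxyphenyl)acrylate arm bound through oxygen to ring D | COc1cccc(O/C(=C\C(=O)OCC)c2ccc(OC)c(-c3c(OC(C)C)cccc3O/C(=C\C(=O)OCC)c3ccc(OC(C)C)cc3)c2)c1 | intermediate
15 | diacid corresponding to 14 (key-step precursor, both vinyl ethers Z) | COc1cccc(O/C(=C\C(=O)O)c2ccc(OC)c(-c3c(OC(C)C)cccc3O/C(=C\C(=O)O)c3ccc(OC(C)C)cc3)c2)c1 | intermediate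
16 | 7-methoxy-2-{4-methoxy-3-[7-isopropoxy-2-(4-isopropoxyphenyl)-4-oxo-4H-chromen-8-yl]phenyl}-4H-chromen-4-one | COc1ccc2c(=O)cc(-c3ccc(OC)c(-c4c(OC(C)C)ccc5c(=O)cc(-c6ccc(OC(C)C)cc6)oc45)c3)oc2c1 | intermediate
17 | 7-hydroxy-2-(4-hydroxyphenyl)-8-[2-methoxy-5-(7-methoxy-4-oxo-4H-chromen-2-yl)phenyl]-4H-chromen-4-one | COc1ccc2c(=O)cc(-c3ccc(OC)c(-c4c(O)ccc5c(=O)cc(-c6ccc(O)cc6)oc45)c3)oc2c1 | target

Total step count: 11. Longest linear sequence: 8 steps (steps 1, 2, 5, 6, 8, 9, 10, 11; the branch through steps 3 and 4 is equally long).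

Steps most likely to fail

Step 10. The second acylation may stall once the first chromone is formed and protonated. Ring A may be attacked at the carbon flanked by both oxygens. Isopropyl groups may be lost under the acid and re-attach to an arene. The fallback sets out from 15 and returns at 16. The diacid would be converted with oxalyl chloride and catalytic DMF in CH2Cl2 into the bis(acid chloride) of 15 F1. This would then be cyclised with SnCl4 in CH2Cl2 at −20 to 0 °C. That is a discrete acyl chloride Friedel–Crafts acylation under a Lewis acid at low temperature, in place of dehydration in a Brønsted acid. Material that has lost an isopropyl group in either variant should still converge on 17 in step 11.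

Step 5. Protodeboronation of the 2,6-dioxygenated boronate under aqueous base may outrun a slow transmetalation to a crowded palladium centre. The fallback sets out from aryllithium 8 (generated from 7 as in step 4) and bromide 5, and returns at 10. The aryllithium would be transmetalated with ZnCl2 in THF to [2-isopropoxy-6-(methoxymethoxy)phenyl]zinc chloride F2. This would be coupled with 5 using Pd(OAc)2 and SPhos in THF at 60 °C (Negishi coupling), which needs neither base nor water and is tolerated by the ester.

Step 8. Addition of the flanked ring D phenoxide may be slow. In that time alkynoate 13 may be consumed by base-mediated side reactions, or aryloxy groups may exchange on the vinyl ether already present. The fallback sets out from 13 and 11 and returns at 14. Alkynoate 13 would be hydrochlorinated with LiCl in AcOH at 80 °C to ethyl (Z)-3-chloro-3-(4-isopropoxyphenyl)prop-2-enoate F3. Its chloride would then be displaced by the phenoxide of 11 (Cs2CO3, DMF, 60 °C). This is addition–elimination on a base-stable beta-chloroenoate (nucleophilic vinylic substitution) instead of addition to an alkyne.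

Further compounds
F1 | step 10 | bis(acid chloride) of 15, (Z)-3-[2'-{[(Z)-3-chloro-1-(4-isopropoxyphenyl)-3-oxoprop-1-en-1-yl]oxy}-6'-isopropoxy-6-methoxybiphenyl-3-yl]-3-(3-methoxyphenoxy)prop-2-enoyl chloride | COc1cccc(O/C(=C\C(=O)Cl)c2ccc(OC)c(-c3c(OC(C)C)cccc3O/C(=C\C(=O)Cl)c3ccc(OC(C)C)cc3)c2)c1
F2 | step 5 | [2-isopropoxy-6-(methoxymethoxy)phenyl]zinc chloride | Cl[Zn]c1c(OCOC)cccc1OC(C)C
F3 | step 8 | ethyl (Z)-3-chloro-3-(4-isopropoxyphenyl)prop-2-enoate | CCOC(=O)/C=C(\Cl)c1ccc(OC(C)C)cc1
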